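The route rests on disconnecting the O–C8 bond of the oxolane ring (O, C5–C8). C8 is an ether carbon propargylic to C9≡C10, an alkyne that becomes terminal once the C10–C11 bond to the bromotriene chain is cut, so a copper allenylidene can be raised there. In one operation the key step should close the ring, form the C–O bond and set C8 as (S), trans to the C5 side chain, from either C8 epimer of its precursor. That precursor is an open-chain methyl (5R)-5-hydroxydec-9-ynoate carrying a pentafluorobenzoate at C8, made from an ynone by asymmetric transfer hydrogenation. The C11–C20 chain is then attached by Sonogashira coupling and finished by a (Z)-selective bromo-olefination.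

Key step: step 9

Numbering: C1 is the ester carbon and C20 the CHBr carbon of the target chain; the ring oxygen bridges C5 and C8.

Assumption: (S,S)-Ph-pybox is written as the ligand antipode matched to the (5R) centre for the (8S) ether; if the pairing proves mismatched, the (R,R)-ligand is used with no other change.

Step 1
Reactants: 1 methyl 5-chloro-5-oxopentanoate; 2 3,3-diethoxyprop-1-yne
Product: 3 methyl 8,8-diethoxy-5-oxooct-6-ynoate
Conditions: PdCl2(PPh3)2 (2 mol%), CuI (4 mol%), Et3N (1.1 equiv), THF, rt
Reagents that add atoms: none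
Why: Acyl Sonogashira coupling: zerovalent palladium inserts into the C–Cl bond, the copper acetylide of 2 transmetalates and reductive elimination should give the ynone, while one equivalent of Et3N at room temperature leaves the methyl ester and the acetal alone.

Step 2
Reactants: 3 methyl 8,8-diethoxy-5-oxooct-6-ynoate
Product: 4 methyl (5R)-8,8-diethoxy-5-hydroxyoct-6-ynoate
Conditions: RuCl(p-cymene)[(R,R)-TsDPEN] (1 mol%), KOH (1.2 mol%), iPrOH, rt
Reagents that add atoms: none
Why: Asymmetric transfer hydrogenation of an alkynyl ketone (Noyori type): hydride and proton pass from the Ru–H/N–H pair in a six-membered transition state in which the alkynyl group takes the place usually held by an aryl group, so the (R,R)-ligand should set C5 as (R) without touching the triple bond, ester or acetal.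

Step 3
Reactants: 4 methyl (5R)-8,8-diethoxy-5-hydroxyoct-6-ynoate
Product: 5 methyl (5R)-5-[(tert-butyldimethylsilyl)oxy]-8,8-diethoxyoct-6-ynoate
Conditions: TBSCl (1.2 equiv), imidazole (2.5 equiv), DMF, 0 °C → rt
Reagents that add atoms: tert-butyldimethylsilyl chloride, CC(C)(C)[Si](C)(C)Cl
Why: Imidazole-promoted silylation of a secondary alcohol, placed here so that the C5 hydroxyl can neither lactonise onto C1 nor form a lactol once C8 becomes an aldehyde.

Step 4
Reactants: 5 methyl (5R)-5-[(tert-butyldimethylsilyl)oxy]-8,8-diethoxyoct-6-ynoate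
Product: 6 methyl (5R)-5-[(tert-butyldimethylsilyl)oxy]-8,8-diethoxyoctanoate
Conditions: H2 (1 atm), 10% Pd/C, NaHCO3 (solid), EtOAc, rt
Reagents that add atoms: none
Why: Heterogeneous catalytic hydrogenation should saturate C6≡C7 and leave the C5 centre, the silyl ether, the acetal and the ester unchanged, the bicarbonate guarding against acid traces on the catalyst.

Step 5
Reactants: 6 methyl (5R)-5-[(tert-butyldimethylsilyl)oxy]-8,8-diethoxyoctanoate
Product: 7 methyl (5R)-5-[(tert-butyldimethylsilyl)oxy]-8-oxooctanoate
Conditions: PPTS (0.2 equiv), acetone/H2O (10:1), 45 °C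
Reagents that add atoms: water, O
Why: Acid-catalysed acetal hydrolysis under PPTS is mild enough to spare a secondary TBS ether and a methyl ester and should free the C8 aldehyde.

Step 6
Reactants: 7 methyl (5R)-5-[(tert-butyldimethylsilyl)oxy]-8-oxooctanoate; 8 ethynylmagnesium bromide
Product: 9 methyl (5R)-5-[(tert-butyldimethylsilyl)oxy]-8-hydroxydec-9-ynoate (both C8 epimers)
Conditions: HC≡CMgBr (1.2 equiv, 0.5 M in THF), THF, –78 → –40 °C; aq. NH4Cl
Reagents that add atoms: none
Why: Grignard 1,2-addition to an aldehyde is far faster than attack on a methyl ester at low temperature, and C8 is left uncontrolled on purpose because the key step flattens that carbon.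

Step 7
Reactants: 9 methyl (5R)-5-[(tert-butyldimethylsilyl)oxy]-8-hydroxydec-9-ynoate (both C8 epimers)
Product: 10 methyl (5R)-5-[(tert-butyldimethylsilyl)oxy]-8-[(pentafluorobenzoyl)oxy]dec-9-ynoate (both C8 epimers)
Conditions: C6F5COCl (1.3 equiv), Et3N (2 equiv), DMAP (5 mol%), CH2Cl2, 0 °C
Reagents that add atoms: pentafluorobenzoyl chloride, O=C(Cl)c1c(F)c(F)c(F)c(F)c1F
Why: DMAP-catalysed esterification of the propargylic alcohol; a pentafluorobenzoate is chosen over a simple acetate because alkyl-substituted propargylic esters ionise reluctantly from their copper acetylides and profit from the better leaving group.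

Step 8
Reactants: 10 methyl (5R)-5-[(tert-butyldimethylsilyl)oxy]-8-[(pentafluorobenzoyl)oxy]dec-9-ynoate (both C8 epimers)
Product: 11 methyl (5R)-5-hydroxy-8-[(pentafluorobenzoyl)oxy]dec-9-ynoate (both C8 epimers)
Conditions: HF·pyridine, pyridine, THF, 0 °C → rt; NaHCO3 work-up; used at once
Reagents that add atoms: none
Why: Fluoride-mediated desilylation under pyridine-buffered conditions passes through no alkoxide, so the freed C5 hydroxyl should neither lactonise onto C1 nor take over the acyl group from O8, and the esters and the alkyne are inert to HF·pyridine.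

Step 9
Reactants: 11 methyl (5R)-5-hydroxy-8-[(pentafluorobenzoyl)oxy]dec-9-ynoate (both C8 epimers)
Product: 12 methyl 4-[(2R,5S)-5-ethynyloxolan-2-yl]butanoate
Conditions: CuOTf·½C6H6 (5 mol%), (S,S)-Ph-pybox (10 mol%), iPr2NEt (1.2 equiv), THF, –20 → 0 °C, Ar
Reagents that add atoms: none
Why: Proposed new method: the monovalent copper–pybox complex should metalate C10 of the terminal alkyne with the help of iPr2NEt, expel pentafluorobenzoate from C8 and so give a copper allenylidene (Cu=C10=C9=C8) in which C8 is trigonal, which is why both C8 epimers of 11 feed one intermediate; the C5 hydroxyl then adds to C8, and protonation of the resulting copper acetylide returns the terminal alkyne and the catalyst. The closest known reaction types are copper–pybox-catalysed enantioselective propargylic etherification and amination of terminal propargylic esters, intramolecular amination included, and the use of pentafluorobenzoates for alkyl-substituted propargylic substrates; ring closure by a tethered aliphatic alcohol onto an alkyl-substituted allenylidene under ligand control is the untested extension. The oxolane ring (O, C5, C6, C7, C8) closes in a 5-exo-trig mode, the C8=C9 bond of the allenylidene lying outside the new ring. The new stereocentre C8 is set by the chiral pybox on the copper bound at C10, which shields one face of the planar C8 while the C5 side chain sits pseudo-equatorial in the envelope-like transition state; the matched ligand antipode should give the (8S), 2,5-trans ring. The step needs O-alkylation to outrun δ-lactonisation, loss of a C7 proton to an enyne and capture by any external nucleophile, which the 1,4-spacing of hydroxyl and C8, the non-nucleophilic solvent, the hindered amine and the low temperature are meant to secure.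

Step 10
Reactants: 13 hept-6-yn-1-ol
Product: 15 (6E)-7-iodohept-6-en-1-ol, via alkenylzirconocene chloride 14 (not isolated)
Conditions: Cp2Zr(H)Cl (2.3 equiv), THF, rt; then I2 (1.1 equiv), 0 °C
Reagents that add atoms: iodine, II
Why: Hydrozirconation–iodination: the first equivalent of Cp2Zr(H)Cl caps the hydroxyl as a zirconium alkoxide, the second adds Zr–H syn across the alkyne with zirconium on the terminal carbon, and iodinolysis with retention should give the (E)-iodoalkene only.

Step 11
Reactants: 15 (6E)-7-iodohept-6-en-1-ol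
Product: 16 (6E)-7-iodohept-6-enal
Conditions: PhI(OAc)2 (1.1 equiv), TEMPO (10 mol%), CH2Cl2, rt
Reagents that add atoms: none
Why: TEMPO-catalysed oxidation with PhI(OAc)2 as the terminal oxidant stops at the aldehyde and does not touch the alkenyl iodide.

Step 12
Reactants: 16 (6E)-7-iodohept-6-enal
Product: 17 (2E,8E)-9-iodonona-2,8-dienal
Conditions: Ph3P=CHCHO (1.15 equiv), toluene, 80 °C
Reagents that add atoms: (triphenylphosphoranylidene)acetaldehyde, O=CC=P(c1ccccc1)(c1ccccc1)c1ccccc1
Why: Wittig olefination with the stabilised formyl ylide is (E)-selective under thermodynamic control of the oxaphosphetane, and the small excess of ylide is meant to stop at the enal.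

Step 13
Reactants: 12 methyl 4-[(2R,5S)-5-ethynyloxolan-2-yl]butanoate; 17 (2E,8E)-9-iodonona-2,8-dienal
Product: 18 methyl 4-[(2R,5S)-5-[(3E,9E)-11-oxoundeca-3,9-dien-1-yn-1-yl]oxolan-2-yl]butanoate
Conditions: Pd(PPh3)4 (5 mol%), CuI (10 mol%), Et3N (3 equiv), THF (degassed), rt
Reagents that add atoms: none
Why: Sonogashira coupling of a terminal alkyne with an (E)-alkenyl iodide runs at room temperature with retention of the alkene geometry, and the enal, the ester and the C8 ether centre are spectators.

Step 14
Reactants: 18 methyl 4-[(2R,5S)-5-[(3E,9E)-11-oxoundeca-3,9-dien-1-yn-1-yl]oxolan-2-yl]butanoate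
Product: 19 methyl 4-[(2R,5S)-5-[(3E,9E,11Z)-12-bromododeca-3,9,11-trien-1-yn-1-yl]oxolan-2-yl]butanoate
Conditions: [Ph3PCH2Br]Br (1.6 equiv), KOtBu (1.5 equiv), THF, –78 °C; then 18, –78 → –30 °C
Reagents that add atoms: (bromomethyl)triphenylphosphonium bromide, BrC[P+](c1ccccc1)(c1ccccc1)c1ccccc1.[Br-]
Why: Wittig olefination with the non-stabilised bromo-ylide Ph3P=CHBr under cold, kinetic conditions should give mainly the (Z)-bromoalkene through the cis-oxaphosphetane, and the slight shortfall of base keeps the methyl ester and both ring centres safe.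

Compound list
1 | methyl 5-chloro-5-oxopentanoate | COC(=O)CCCC(=O)Cl | starting material
2 | 3,3-diethoxyprop-1-yne | CCOC(OCC)C#C | starting material
3 | methyl 8,8-diethoxy-5-oxooct-6-ynoate | COC(=O)CCCC(=O)C#CC(OCC)OCC | intermediate
4 | methyl (5R)-8,8-diethoxy-5-hydroxyoct-6-ynoate | COC(=O)CCC[C@@H](O)C#CC(OCC)OCC | intermediate
5 | methyl (5R)-5-[(tert-butyldimethylsilyl)oxy]-8,8-diethoxyoct-6-ynoate | COC(=O)CCC[C@@H](O[Si](C)(C)C(C)(C)C)C#CC(OCC)OCC | intermediate
6 | methyl (5R)-5-[(tert-butyldimethylsilyl)oxy]-8,8-diethoxyoctanoate | COC(=O)CCC[C@@H](O[Si](C)(C)C(C)(C)C)CCC(OCC)OCC | intermediate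
7 | methyl (5R)-5-[(tert-butyldimethylsilyl)oxy]-8-oxooctanoate | COC(=O)CCC[C@@H](O[Si](C)(C)C(C)(C)C)CCC=O | intermediate
8 | ethynylmagnesium bromide | C#C[Mg]Br | starting material
9 | methyl (5R)-5-[(tert-butyldimethylsilyl)oxy]-8-hydroxydec-9-ynoate (both C8 epimers) | COC(=O)CCC[C@@H](O[Si](C)(C)C(C)(C)C)CCC(O)C#C | intermediate
10 | methyl (5R)-5-[(tert-butyldimethylsilyl)oxy]-8-[(pentafluorobenzoyl)oxy]dec-9-ynoate (both C8 epimers) | COC(=O)CCC[C@@H](O[Si](C)(C)C(C)(C)C)CCC(OC(=O)c1c(F)c(F)c(F)c(F)c1F)C#C | intermediate
11 | methyl (5R)-5-hydroxy-8-[(pentafluorobenzoyl)oxy]dec-9-ynoate (both C8 epimers) | COC(=O)CCC[C@@H](O)CCC(OC(=O)c1c(F)c(F)c(F)c(F)c1F)C#C | intermediate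
12 | methyl 4-[(2R,5S)-5-ethynyloxolan-2-yl]butanoate | COC(=O)CCC[C@@H]1CC[C@@H](C#C)O1 | intermediate
13 | hept-6-yn-1-ol | OCCCCCC#C | starting material
14 | (E)-Cp2Zr(Cl)CH=CH(CH2)5OZr(Cl)Cp2, the alkenylzirconocene chloride with the hydroxyl held as a zirconium alkoxide | Cl[Zr](/C=C/CCCCCO[Zr](Cl)(C1C=CC=C1)C1C=CC=C1)(C1C=CC=C1)C1C=CC=C1 | intermediate
15 | (6E)-7-iodohept-6-en-1-ol | OCCCCC/C=C/I | intermediate
16 | (6E)-7-iodohept-6-enal | O=CCCCC/C=C/I | intermediate
17 | (2E,8E)-9-iodonona-2,8-dienal | O=C/C=C/CCCC/C=C/I | intermediate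
18 | methyl 4-[(2R,5S)-5-[(3E,9E)-11-oxoundeca-3,9-dien-1-yn-1-yl]oxolan-2-yl]butanoate | COC(=O)CCC[C@@H]1CC[C@@H](C#C/C=C/CCCC/C=C/C=O)O1 | intermediate
19 | methyl 4-[(2R,5S)-5-[(3E,9E,11Z)-12-bromododeca-3,9,11-trien-1-yn-1-yl]oxolan-2-yl]butanoate | COC(=O)CCC[C@@H]1CC[C@@H](C#C/C=C/CCCC/C=C/C=C\Br)O1 | target

Total step count: 14 (steps 1–9, 13 and 14 on the main line; steps 10–12 for the C11–C19 iodo-enal).
Longest linear sequence: 11 steps (1 to 9, then 13 and 14).

Steps most likely to fail

1. Step 9 (the new method). The alkyl-substituted ester may ionise too slowly from its copper acetylide, the allenylidene may lose a C7 proton to give an enyne, the free hydroxy ester may lactonise while waiting, or the closure may show poor facial selectivity at C8. The fallback uses known chemistry, sets out from 9 and returns at 12. Dess–Martin oxidation of 9 should give the ethynyl ketone methyl (5R)-5-[(tert-butyldimethylsilyl)oxy]-8-oxodec-9-ynoate F1. Midland reduction with (R)-Alpine-Borane (B-isopinocampheyl-9-BBN from (+)-α-pinene), which turns alkyl ethynyl ketones into (R)-carbinols, should give methyl (5R,8R)-5-[(tert-butyldimethylsilyl)oxy]-8-hydroxydec-9-ynoate F2. MsCl/Et3N in CH2Cl2 at 0 °C should give methyl (5R,8R)-5-[(tert-butyldimethylsilyl)oxy]-8-[(methanesulfonyl)oxy]dec-9-ynoate F3. HF·pyridine then frees the C5 hydroxyl to give methyl (5R,8R)-5-hydroxy-8-[(methanesulfonyl)oxy]dec-9-ynoate F4. On warming with 2,6-lutidine in MeCN, F4 should close by intramolecular SN2 etherification (5-exo-tet) with inversion at C8, giving the (8S) ether 12 without an alkoxide stage.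

2. Step 14. The bromo-ylide may add to the conjugated aldehyde with insufficient (Z)-selectivity, and the geometric isomers may be hard to separate at the last stage. The fallback sets out from 18 and returns at 19, and moves the stereocontrol from ylide kinetics to a selective oxidative addition. Ramirez dibromo-olefination (CBr4, PPh3, Et3N, CH2Cl2, 0 °C) should give methyl 4-[(2R,5S)-5-[(3E,9E)-12,12-dibromododeca-3,9,11-trien-1-yn-1-yl]oxolan-2-yl]butanoate F5. Hydrodebromination with Bu3SnH (1.05 equiv) and Pd(PPh3)4 in toluene at room temperature follows: zerovalent palladium inserts into the less hindered C–Br bond trans to C18 and hydride replaces that bromine with retention, leaving the (Z)-bromide 19.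

3. Step 12. The product enal may react with a second ylide to give the vinylogous dienal, and the alkene geometry may erode at 80 °C. The fallback sets out from 16 and returns at 17 by a three-step homologation that cannot over-react. Horner–Wadsworth–Emmons olefination with triethyl phosphonoacetate and NaH in THF at 0 °C should give ethyl (2E,8E)-9-iodonona-2,8-dienoate F6. Reduction with iBu2AlH in CH2Cl2 at –78 °C should give (2E,8E)-9-iodonona-2,8-dien-1-ol F7. Allylic oxidation with MnO2 in CH2Cl2 then gives 17.

Further compounds
F1 | step 9 | methyl (5R)-5-[(tert-butyldimethylsilyl)oxy]-8-oxodec-9-ynoate | COC(=O)CCC[C@@H](O[Si](C)(C)C(C)(C)C)CCC(=O)C#C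
F2 | step 9 | methyl (5R,8R)-5-[(tert-butyldimethylsilyl)oxy]-8-hydroxydec-9-ynoate | COC(=O)CCC[C@@H](O[Si](C)(C)C(C)(C)C)CC[C@@H](O)C#C
F3 | step 9 | methyl (5R,8R)-5-[(tert-butyldimethylsilyl)oxy]-8-[(methanesulfonyl)oxy]dec-9-ynoate | COC(=O)CCC[C@@H](O[Si](C)(C)C(C)(C)C)CC[C@@H](OS(C)(=O)=O)C#C
F4 | step 9 | methyl (5R,8R)-5-hydroxy-8-[(methanesulfonyl)oxy]dec-9-ynoate | COC(=O)CCC[C@@H](O)CC[C@@H](OS(C)(=O)=O)C#C
F5 | step 14 | methyl 4-[(2R,5S)-5-[(3E,9E)-12,12-dibromododeca-3,9,11-trien-1-yn-1-yl]oxolan-2-yl]butanoate | COC(=O)CCC[C@@H]1CC[C@@H](C#C/C=C/CCCC/C=C/C=C(Br)Br)O1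
F6 | step 12 | ethyl (2E,8E)-9-iodonona-2,8-dienoate | CCOC(=O)/C=C/CCCC/C=C/I
F7 | step 12 | (2E,8E)-9-iodonona-2,8-dien-1-ol | OC/C=C/CCCC/C=C/I
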